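**Strategy.** The seven-membered ring of the target (C1, C5–C10) carries an epoxidised allylic alcohol: the C8(Me)–C9 epoxide lies next to the C10 carbinol. This unit is traced back to a 9-bromo-Δ8-10α-ol, which arises by inserting C9 into the C8=C10 bond of a trans-hydrindene. The key step opens a gem-dibromocyclopropane fused across C8/C10 with AgClO4 in aqueous acetone. In one operation the six-membered ring grows to the cycloheptene with C9 as a ring member, and the C10–O bond and the C10 stereocentre are formed. The precursor is a trans-fused cyclopentane–cyclohexane carrying the C1 methyl, the C4 isopropyl carbinol and the C6 oxygen, the two oxygens tied as an inert di-tert-butylsilylene.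

Key step: step 7

Convention: atom numbers C1–C10 are those of the target skeleton ("daucane": C1 angular-methyl carbon, C4 isopropyl carbinol, C5 fusion CH, C6–C10 round the larger ring) and are kept for all intermediates; β is the face of the C1 methyl.
Assumption: the antipode of the chiral carbene ligand in step 2 is the one that delivers vinyl to the enone face leading to the enolate of (S)-3-methyl-3-vinylcyclopentanone.

Step 1
Reactants: 1 3-methylbut-3-en-1-ol
Product: 2 3-methylbut-3-enal
Conditions: Dess–Martin periodinane, CH2Cl2, 0 °C; used at once as a solution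
Reagents that add atoms: none
Why: Dess–Martin oxidation stops at the aldehyde under non-basic conditions, so the β,γ-alkene should not move into conjugation; no stereocentre is formed.

Step 2
Reactants: 3 3-methylcyclopent-2-en-1-one; 4 vinylmagnesium bromide; 2 3-methylbut-3-enal
Product: 7 (2S,3R)-3-methyl-2-[(1S)-3-methyl-1-(trimethylsilyloxy)but-3-en-1-yl]-3-vinylcyclopentan-1-one, via magnesium enolate 5 (not isolated), via magnesium aldolate 6 (not isolated)
Conditions: Cu(OTf)2 (3 mol%), chiral imidazolinium salt (carbene precursor, 4 mol%), 4, Et2O, −30 °C; then 2, −78 °C; then Me3SiCl, Et3N, −78 °C → 0 °C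
Reagents that add atoms: chlorotrimethylsilane, C[Si](C)(C)Cl
Why: Copper–carbene-catalysed asymmetric conjugate addition of a Grignard reagent to a 3-substituted cycloalkenone sets the C1 quaternary centre by catalyst control and leaves the regiodefined magnesium enolate 5, which adds to 2 through a chair Zimmerman–Traxler transition state (cyclic enolate, hence the anti C5/C6 relationship) on the face anti to the pseudo-axial vinyl group, i.e. cis to the methyl (only a moderate preference between methyl and vinyl is expected, and the C5 epimer is to be removed by chromatography), before the aldolate is capped as its trimethylsilyl ether to block retro-aldol cleavage.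

Step 3
Reactants: 7 (2S,3R)-3-methyl-2-[(1S)-3-methyl-1-(trimethylsilyloxy)but-3-en-1-yl]-3-vinylcyclopentan-1-one; 8 isopropylmagnesium chloride
Product: 10 (1R,2S,3R)-2-[(1S)-1-hydroxy-3-methylbut-3-en-1-yl]-3-methyl-1-(propan-2-yl)-3-vinylcyclopentan-1-ol, via silyl ether alcohol 9 (not isolated)
Conditions: 8, CeCl3, THF, −78 °C; then K2CO3, MeOH, 0 °C
Reagents that add atoms: none
Why: Organocerium 1,2-addition suppresses enolisation and reduction of the hindered ketone, the isopropyl group attacking C4 from the α face anti to the bulky C5 side chain so that the new C4–OH is β (cis to C6), and methanolysis then removes the labile trimethylsilyl ether.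

Step 4
Reactants: 10 (1R,2S,3R)-2-[(1S)-1-hydroxy-3-methylbut-3-en-1-yl]-3-methyl-1-(propan-2-yl)-3-vinylcyclopentan-1-ol
Product: 11 4β,6α-O-(di-tert-butylsilylene) derivative of diol 10 (six-membered dioxasilinane cis-fused to the cyclopentane at C4–C5)
Conditions: tBu2Si(OTf)2, 2,6-lutidine, CH2Cl2, 0 °C → 20 °C
Reagents that add atoms: di-tert-butylsilyl bis(trifluoromethanesulfonate), CC(C)(C)[Si](OS(=O)(=O)C(F)(F)F)(OS(=O)(=O)C(F)(F)F)C(C)(C)C
Why: Silylene protection of a 1,3-diol: the bis-triflate silylates the secondary C6–OH and closes intramolecularly onto the tertiary C4–OH, giving a ring that is stable to base and organolithiums and cannot act as a neighbouring group later; no stereocentre changes.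

Step 5
Reactants: 11 4β,6α-O-(di-tert-butylsilylene) derivative of diol 10
Product: 12 trans-hydrindene with the C8=C10 alkene (1β,8-dimethyl; 4α-isopropyl; 5α-H; 4β,6α-O-silylene)
Conditions: second-generation Grubbs catalyst (5 mol%), toluene, 80 °C
Reagents that add atoms: none
Why: Ring-closing olefin metathesis between the vinyl group on C1 and the 1,1-disubstituted methallyl olefin forms the trisubstituted C8=C10 bond of the six-membered ring with loss of ethene, the trans ring fusion following from the C1/C5 configuration already present.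

Step 6
Reactants: 12 trans-hydrindene with the C8=C10 alkene; 13 bromoform
Product: 14 gem-dibromocyclopropane-fused trans-hydrindane (C9 = CBr2 bridging C8 and C10 on the α face; 8β-methyl; 10β-H; 4β,6α-O-silylene)
Conditions: 13, KOtBu, pentane, −10 °C → 20 °C
Reagents that add atoms: none
Why: Dibromocarbene, formed by α-elimination from bromoform, adds stereospecifically to the only alkene from the α face anti to the axial C1 methyl to give the cis-fused cyclopropane; both new centres are consumed again in step 7, so the face of addition is not critical.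

Step 7
Reactants: 14 gem-dibromocyclopropane-fused trans-hydrindane
Product: 15 9-bromo-4β,6α-O-(di-tert-butylsilylene)dauc-8-en-10α-ol
Conditions: AgClO4 (3 equiv), acetone/H2O (9:1), 20 °C, dark
Reagents that add atoms: water, O
Why: Ag+ pulls off the endo bromide (the one lying under the six-membered ring) while the C8–C10 σ bond opens in a disrotatory two-electron electrocyclic process, so a 2-bromocycloheptenyl cation delocalised over C8–C9–C10 results, which water captures at C10. The closest known reaction type is the silver-assisted solvolytic ring expansion of 7,7-dibromobicyclo[4.1.0]heptanes to 2-bromocyclohept-2-en-1-ols. The seven-membered ring (C1, C5–C10) is not closed by a cyclisation but arises by cleavage of the bond shared by the three- and six-membered rings, the former carbene carbon becoming C9, so no exo or endo mode applies. The one new stereocentre, C10, is set by the axial C1 methyl: water enters pseudo-axially on the α face anti to it, and the 10α-alcohol is also the epimer free of allylic strain with the C9 bromine. The step needs capture at C10 and not at C8: the tertiary C8 carbinol, should it form, re-ionises readily in the perchloric acid released (left unbuffered until work-up) and drains into the secondary alcohol with the tetrasubstituted bromoalkene, which ionises far more slowly. The silylene makes this safe, since its oxygens cannot reach C8 or C10 as neighbouring groups (an acyl group on O6 would deliver oxygen to C8), the C4 oxygen is trans to C10, and the di-tert-butylsilicon should tolerate the dilute acid.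

Step 8
Reactants: 15 9-bromo-4β,6α-O-(di-tert-butylsilylene)dauc-8-en-10α-ol
Product: 17 4β,6α-O-(di-tert-butylsilylene)dauc-8-en-10α-ol, via dilithio species 16 (not isolated)
Conditions: t-BuLi (3.3 equiv), THF, −78 °C; then MeOH
Reagents that add atoms: none
Why: After deprotonation of the hydroxyl, lithium–bromine exchange on the vinyl bromide gives a ring vinyllithium that methanol protonates, the hindered silylene resisting attack at −78 °C and C10 staying untouched.

Step 9
Reactants: 17 4β,6α-O-(di-tert-butylsilylene)dauc-8-en-10α-ol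
Product: 18 10α-(4-methoxybenzyloxy)-4β,6α-O-(di-tert-butylsilylene)dauc-8-ene
Conditions: NaH, 4-methoxybenzyl chloride, Bu4NI (cat.), THF/DMF, 0 °C → 20 °C
Reagents that add atoms: 4-methoxybenzyl chloride, COc1ccc(CCl)cc1
Why: Williamson etherification of the only free hydroxyl gives a temporary ether that distinguishes C10–OH from the C6–OH unveiled next.

Step 10
Reactants: 18 10α-(4-methoxybenzyloxy)-4β,6α-O-(di-tert-butylsilylene)dauc-8-ene
Product: 19 10α-(4-methoxybenzyloxy)dauc-8-ene-4β,6α-diol
Conditions: HF·pyridine, pyridine, THF, 0 °C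
Reagents that add atoms: none
Why: Fluoride cleaves both Si–O bonds of the silylene, while the benzylic ether, the allylic system and all stereocentres should be unaffected.

Step 11
Reactants: 19 10α-(4-methoxybenzyloxy)dauc-8-ene-4β,6α-diol; 20 angelic acid
Product: 22 6α-angeloyloxy-10α-(4-methoxybenzyloxy)dauc-8-en-4β-ol, via mixed anhydride 21 (not isolated)
Conditions: 20, 2,4,6-trichlorobenzoyl chloride, Et3N, toluene, 20 °C; then 19, toluene, 80 °C
Reagents that add atoms: none
Why: Yamaguchi-type acyl transfer from the mixed anhydride, run without a nucleophilic catalyst to avoid Z→E isomerisation to the tiglate, should acylate only the secondary C6–OH, the tertiary C4–OH being unreactive and the C10 oxygen blocked.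

Step 12
Reactants: 22 6α-angeloyloxy-10α-(4-methoxybenzyloxy)dauc-8-en-4β-ol
Product: 23 6α-angeloyloxydauc-8-ene-4β,10α-diol
Conditions: DDQ, CH2Cl2/pH 7 phosphate buffer, 0 °C
Reagents that add atoms: none
Why: DDQ cleaves the electron-rich 4-methoxybenzyl ether oxidatively (hydride abstraction, then hydrolysis of the oxocarbenium ion) and should leave the ester, the alkene and the alcohols intact.

Step 13
Reactants: 23 6α-angeloyloxydauc-8-ene-4β,10α-diol
Product: 24 6α-angeloyloxy-8α,9α-epoxydaucane-4β,10α-diol
Conditions: VO(acac)2 (5 mol%), t-BuOOH, CH2Cl2, 0 °C → 20 °C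
Reagents that add atoms: tert-butyl hydroperoxide, CC(C)(C)OO
Why: Hydroxyl-directed vanadium-catalysed epoxidation delivers the peroxide oxygen to the α face of C8=C9, syn to the pseudo-axial 10α-OH bound to the metal, setting C8 and C9, while the electron-poor angelate alkene should not react.

Compound list
1 | 3-methylbut-3-en-1-ol | CC(=C)CCO | starting material
2 | 3-methylbut-3-enal | CC(=C)CC=O | intermediate
3 | 3-methylcyclopent-2-en-1-one | CC1=CC(=O)CC1 | starting material
4 | vinylmagnesium bromide | C=C[Mg]Br | starting material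
5 | bromomagnesium enolate of (S)-3-methyl-3-vinylcyclopentanone, enolised toward the carbon next to the quaternary centre (not isolated) | C=C[C@@]1(C)CCC(O[Mg]Br)=C1 | intermediate
6 | bromomagnesium aldolate, anti aldol with the side chain cis to the ring methyl (not isolated) | C=C(C)C[C@H](O[Mg]Br)[C@H]1C(=O)CC[C@]1(C)C=C | intermediate
7 | (2S,3R)-3-methyl-2-[(1S)-3-methyl-1-(trimethylsilyloxy)but-3-en-1-yl]-3-vinylcyclopentan-1-one | C=C(C)C[C@H](O[Si](C)(C)C)[C@H]1C(=O)CC[C@]1(C)C=C | intermediate
8 | isopropylmagnesium chloride | CC(C)[Mg]Cl | starting material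
9 | (1R,2S,3R)-3-methyl-2-[(1S)-3-methyl-1-(trimethylsilyloxy)but-3-en-1-yl]-1-(propan-2-yl)-3-vinylcyclopentan-1-ol (not isolated) | C=C(C)C[C@H](O[Si](C)(C)C)[C@@H]1[C@@](C)(C=C)CC[C@@]1(O)C(C)C | intermediate
10 | (1R,2S,3R)-2-[(1S)-1-hydroxy-3-methylbut-3-en-1-yl]-3-methyl-1-(propan-2-yl)-3-vinylcyclopentan-1-ol | C=C(C)C[C@H](O)[C@@H]1[C@@](C)(C=C)CC[C@@]1(O)C(C)C | intermediate
11 | 4β,6α-O-(di-tert-butylsilylene) derivative of diol 10 | CC(C)(C)[Si]2(C(C)(C)C)O[C@@H](CC(C)=C)[C@@H]1[C@@](C)(C=C)CC[C@@]1(O2)C(C)C | intermediate
12 | trans-hydrindene, C8=C10 alkene, 1β,8-dimethyl, 4α-isopropyl, 5α-H, 4β,6α-O-(di-tert-butylsilylene) | CC(C)(C)[Si]3(C(C)(C)C)O[C@H]1CC(C)=C[C@@]2(C)CC[C@@](O3)(C(C)C)[C@H]12 | intermediate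
13 | bromoform | BrC(Br)Br | starting material
14 | gem-dibromocyclopropane-fused trans-hydrindane, CBr2 (C9) bridging C8 and C10 on the α face, 8β-methyl, 10β-H, 4β,6α-O-(di-tert-butylsilylene) | CC(C)(C)[Si]4(C(C)(C)C)O[C@H]1C[C@@]2(C)C(Br)(Br)[C@H]2[C@@]3(C)CC[C@@](O4)(C(C)C)[C@H]13 | intermediate
15 | 9-bromo-4β,6α-O-(di-tert-butylsilylene)dauc-8-en-10α-ol (trans-fused, 1β-methyl, 5α-H) | CC(C)(C)[Si]3(C(C)(C)C)O[C@H]1CC(C)=C(Br)[C@@H](O)[C@@]2(C)CC[C@@](O3)(C(C)C)[C@H]12 | intermediate
16 | C9-lithio C10-lithium alkoxide of 15 after exchange (not isolated) | CC(C)(C)[Si]3(C(C)(C)C)O[C@H]1CC(C)=C([Li])[C@@H](O[Li])[C@@]2(C)CC[C@@](O3)(C(C)C)[C@H]12 | intermediate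
17 | 4β,6α-O-(di-tert-butylsilylene)dauc-8-en-10α-ol | CC(C)(C)[Si]3(C(C)(C)C)O[C@H]1CC(C)=C[C@@H](O)[C@@]2(C)CC[C@@](O3)(C(C)C)[C@H]12 | intermediate
18 | 10α-(4-methoxybenzyloxy)-4β,6α-O-(di-tert-butylsilylene)dauc-8-ene | CC(C)(C)[Si]3(C(C)(C)C)O[C@H]1CC(C)=C[C@@H](OCc4ccc(OC)cc4)[C@@]2(C)CC[C@@](O3)(C(C)C)[C@H]12 | intermediate
19 | 10α-(4-methoxybenzyloxy)dauc-8-ene-4β,6α-diol | O[C@H]1CC(C)=C[C@@H](OCc3ccc(OC)cc3)[C@@]2(C)CC[C@@](O)(C(C)C)[C@H]12 | intermediate
20 | angelic acid, (Z)-2-methylbut-2-enoic acid | C/C=C(/C)C(=O)O | starting material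
21 | angelic 2,4,6-trichlorobenzoic anhydride (not isolated) | C/C=C(/C)C(=O)OC(=O)c1c(Cl)cc(Cl)cc1Cl | intermediate
22 | 6α-angeloyloxy-10α-(4-methoxybenzyloxy)dauc-8-en-4β-ol | C/C=C(/C)C(=O)O[C@H]1CC(C)=C[C@@H](OCc3ccc(OC)cc3)[C@@]2(C)CC[C@@](O)(C(C)C)[C@H]12 | intermediate
23 | 6α-angeloyloxydauc-8-ene-4β,10α-diol | C/C=C(/C)C(=O)O[C@H]1CC(C)=C[C@@H](O)[C@@]2(C)CC[C@@](O)(C(C)C)[C@H]12 | intermediate
24 | 6α-angeloyloxy-8α,9α-epoxydaucane-4β,10α-diol | C/C=C(/C)C(=O)O[C@H]1C[C@@]2(C)O[C@H]2[C@@H](O)[C@@]2(C)CC[C@@](O)(C(C)C)[C@H]12 | target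

Total step count: 13. Longest linear sequence: 13 steps (1 → 24); 12 steps from 3.

Steps most likely to fail

Step 7 (key step). What may go wrong: water is captured at the tertiary terminus C8 and the product does not drain to the C10 alcohol, or the silylene erodes in the acid released. Fallback, from 14 back to 15: the silver-assisted opening is run with CaCO3 as acid scavenger, so that the kinetically formed tertiary alcohol, 9-bromo-4β,6α-O-(di-tert-butylsilylene)dauc-9-en-8α-ol F1, is accepted and isolated with the silylene intact. A separate rhenium-oxo-catalysed 1,3-transposition of the allylic hydroxyl (Ph3SiOReO3, Et2O, 0 °C) then converts F1 into 15; it is suprafacial and runs toward the secondary alcohol with the more substituted alkene.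

Step 2. What may go wrong: stereocontrol is lost in the three-component coupling, above all through weak face selection of the aldehyde at C5, because methyl and vinyl on C1 are of similar size, and through low enantioselectivity in the transfer of the small vinyl group. Fallback, setting out from 2 and 8 (3 and 4 are replaced) and returning at 10: the alkenyl group is made α-branched and methyl becomes the group transferred.
- Stork–Danheiser addition of [1-(dimethylphenylsilyl)vinyl]magnesium bromide to 3-ethoxycyclopent-2-en-1-one, followed by acid hydrolysis, gives 3-[1-(dimethylphenylsilyl)vinyl]cyclopent-2-en-1-one F2.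
- Copper–carbene-catalysed 1,4-addition of MeMgBr (Cu(OTf)2, chiral imidazolinium salt, Et2O) gives the bromomagnesium enolate F3. The bulky silylvinyl group now clearly outranks the methyl, so 2 is taken up anti to it to give the bromomagnesium aldolate F4, and Me3SiCl gives the trimethylsilyl-protected aldol F5.
- iPrMgCl/CeCl3 gives the tertiary alcohol silyl ether F6, and K2CO3/MeOH the silylvinyl diol F7.
- Protodesilylation of the vinylsilane with TBAF in DMSO at 80 °C then gives 10.

Step 11. What may go wrong: acylation of the hindered C6–OH is slow, and the angeloyl unit isomerises from Z to E (tiglate) at the temperature needed. Fallback, from 19 back to 22: the Z-olefin is built on the molecule. Esterification of C6–OH with 2-[bis(2,2,2-trifluoroethoxy)phosphoryl]propanoic acid (DCC, DMAP, CH2Cl2) gives the C6 phosphonopropanoate F8 (epimers at the phosphonate carbon). Still–Gennari olefination with acetaldehyde (KHMDS, 18-crown-6, THF, −78 °C) then gives the (Z)-2-methylbut-2-enoate 22.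

Further compounds
F1 | step 7 | 9-bromo-4β,6α-O-(di-tert-butylsilylene)dauc-9-en-8α-ol | CC(C)(C)[Si]3(C(C)(C)C)O[C@H]1C[C@@](C)(O)C(Br)=C[C@@]2(C)CC[C@@](O3)(C(C)C)[C@H]12
F2 | step 2 | 3-[1-(dimethylphenylsilyl)vinyl]cyclopent-2-en-1-one | C=C([Si](C)(C)c1ccccc1)C1=CC(=O)CC1
F3 | step 2 | bromomagnesium enolate from methyl addition to F2 | C=C([Si](C)(C)c1ccccc1)[C@@]1(C)CCC(O[Mg]Br)=C1
F4 | step 2 | bromomagnesium aldolate from F3 and 2 | C=C(C)C[C@H](O[Mg]Br)[C@H]1C(=O)CC[C@]1(C)C(=C)[Si](C)(C)c1ccccc1
F5 | step 2 | trimethylsilyl-protected aldol bearing the 1-(dimethylphenylsilyl)vinyl group | C=C(C)C[C@H](O[Si](C)(C)C)[C@H]1C(=O)CC[C@]1(C)C(=C)[Si](C)(C)c1ccccc1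
F6 | step 2 | tertiary alcohol silyl ether from isopropyl addition to F5 | C=C(C)C[C@H](O[Si](C)(C)C)[C@@H]1[C@@](C)(C(=C)[Si](C)(C)c2ccccc2)CC[C@@]1(O)C(C)C
F7 | step 2 | diol bearing the 1-(dimethylphenylsilyl)vinyl group | C=C(C)C[C@H](O)[C@@H]1[C@@](C)(C(=C)[Si](C)(C)c2ccccc2)CC[C@@]1(O)C(C)C
F8 | step 11 | 10α-(4-methoxybenzyloxy)-4β-hydroxydauc-8-en-6α-yl 2-[bis(2,2,2-trifluoroethoxy)phosphoryl]propanoate | CC(C(=O)O[C@H]1CC(C)=C[C@@H](OCc3ccc(OC)cc3)[C@@]2(C)CC[C@@](O)(C(C)C)[C@H]12)P(=O)(OCC(F)(F)F)OCC(F)(F)F
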